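(The numbers in the tables were generated by integration with constants of no real substance; noise was put on by code.)

Read the winter flask as a rate before asking anything of the others.

| flask | solid substrate | remark | time |
|---|---|---|---|
| winter | 0.92 M | run made earlier |  |
| Thursday's | 1.0 M |  | 80 min |
| Friday's | 3.0 M |  | 80 min |
| Monday's | 0.80 M |  | 80 min |
| Saturday's | 1.5 M |  | 80 min |
| Sunday's | 2.0 M |  | 80 min |

- winter (time / min: target / %): 3.00: 0.2; 6.00: 0; 12.0: 4.0; 20.0: 4.5; 40.0: 12.6

(each reading ± 1 percentage point)

- given per volume of solution although it is solid: solid substrate
- steps thought possible: starting material -> decomposition product; target <-> isomer of the product B; starting material <-> target; solid substrate <-> starting material; starting material <-> third isomer; starting material <-> isomer of the product A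
- at the start none of the solid substrate is in solution
- what has only dissolved of solid substrate counts as not reacted

1. all flasks from highest to lowest amount of target, in percent of the solid substrate charged, at 80 min (Thursday's / Friday's / Monday's / Saturday's / Sunday's)
2. the amount of target, in percent of the solid substrate charged of the flask you put first, at 80 min
3. the amount of target, in percent of the solid substrate charged of the flask you put last, at 80 min

None of the solid substrate is in solution at the start, and the target still reads 0 % at 6.00 min, so a molecule has first to dissolve and then to take the fork to target. From 12.0 min to 40.0 min the target climbs from 4.0 % to 12.6 %, a slope of 0.00307 min⁻¹. This gain, the fraction of the charge arriving as target per minute, is what I carry.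

I expect two things to bend it: the lag should steepen the curve and the back-steps should flatten it. I let them cancel and hold the gain straight, which puts the winter flask at 24.9 % by 80 min.

I expect a heavier charge to slow the gain itself. I take the steps in solution as first order, so a dissolved molecule has the same chances at its forks in each flask, and I take the dissolving as zero order in the solid substrate. The same amount then enters per minute, and the gain scales by winter charge over flask charge: 1.15 for Monday's and 0.307 for Friday's. This needs solid substrate to remain up to the end, which the winter readings of target do not show.

So I expect the order of rising charge, with Monday's at 28.6 % and Friday's at 7.63 %.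

The forecast gives Monday's > Thursday's > Saturday's > Sunday's > Friday's, with 27 % and 11 %, on the ground that “Solution concentration then caps”, and my Friday's figure is lower than its last value.

The flasks give Monday's > Thursday's > Saturday's > Sunday's > Friday's, from 28.4 % to 7.58 %.

    starting material → decomposition product (k = 1.60 × 10⁻⁵ min⁻¹)
    target ⇌ isomer of the product B (K = 1.70, k = 0.00940 min⁻¹)
    starting material ⇌ target (K = 2.90, k = 0.0260 min⁻¹)
    solid substrate ⇌ starting material, rate k4*(cs4 - [starting material]) while solid is left; crystals form when [starting material] > cs4 (solubility = 0.900 M, k = 0.0130 min⁻¹)
    starting material ⇌ third isomer (K = 6.00, k = 0.0110 min⁻¹)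
    starting material ⇌ isomer of the product A (K = 2.10, k = 0.00410 min⁻¹)

Monday's gives 28.4 % against my 28.6 %, and it still holds 6.37 % of its charge as solid substrate at 80.0 min. Friday's gives 7.58 % against my 7.63 %. The neighbour is Monday's flask read at 30 min. Walking back from the last winter reading with the gain and multiplying by 1.15 gives 11.0 %. That flask holds 8.94 % of target, 2 percentage points less than reckoned, with 61.5 % of its charge still solid substrate.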